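The larch run, charged with twice the partner of the oak run and held at 45 °C against 50 °C, stood flat near 54.9% of triple product, while the oak run stood flat near 15.7%, the mean of its readings.

common to all: starting material 0.30 M
- oak: partner 0.33 M; temperature 50 °C; the very flask that is asked about, followed so far
- larch: partner 0.66 M; temperature 45 °C; run made earlier
- flask: partner 0.330 M; temperature 50 °C; time 15 min

| run | time / min | triple product / % | starting material / % |
|---|---|---|---|
| oak | 2.00 | 14.7 | 39.9 |
| oak | 5.00 | 16.3 | 39.7 |
| oak | 10.0 | 15.1 | 40.8 |
| oak | 15.0 | 16.6 | 40.8 |
| larch | 0.417 | 49.4 | 16.4 |
| larch | 1.00 | 54.3 | 13.3 |
| larch | 2.00 | 54.6 | 13.8 |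
| larch | 3.00 | 54.9 | 13.3 |

(each reading ± 0.5 percentage points)

- triple product, in percent of the starting material first charged, at 15 min
- the remedy with the largest gain of triple product, or "none" below 2 percentage points (Sunday's / Wednesday's / Tuesday's / Saturday's / none)
- triple product present, with what was taken out counted in, in percent of the starting material first charged, after Wednesday's
- triple product present, with what was taken out counted in, in percent of the starting material first charged, after Saturday's

- what is taken out of triple product is counted as made
- additions bring no volume worth counting

- Sunday's: change nothing and wait 5.0 min more
- Wednesday's: at 15 min raise the temperature by 15 K, then wait 5.0 min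
- Tuesday's: at 15 min add partner, 100% of the amount charged, then wait 5.0 min
- Saturday's: at 15 min take out 90% of the triple product then present, then wait 5.0 min

These readings are best reckoned by what is left. The quantity to carry is the partner budget, [partner]/[starting material] as charged, which is 1.10 for the oak flask and 2.20 for the larch run. Taking its name at its word, triple product holds 3 partners. In the oak flask the mean reading of starting material is 40.3%, so 44.0% of the charge is unseen, and this reckoning assumes that it holds at least 1 partner each. On these readings and that assumption, the oak flask has spent at least 0.911 of the budget and has at most 0.190 left. On the same terms the last larch reading gives 31.8% unseen, at least 1.97 spent and at most 0.235 left. A further 0.432 partner per unseen molecule in the oak flask, or 0.739 in the larch run, clears the remainder, so partner can be the limiting reagent in both, with starting material still present.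

The reckoning here therefore takes the flat lines as a stop for want of partner. It puts triple product at 15.7% at 15 min. Sunday's, Wednesday's and Saturday's bring no partner, so each should stay at 15.7%, whereas Tuesday's raises the budget to 2.20 and is the remedy to choose.

The forecast reads the flat line otherwise, “this is equilibrium and not slow kinetics”, and gives 15.7%, Tuesday's, 5% after Wednesday's and 23% after Saturday's, so the two part on those last two remedies.

The flask gives 15.6%, Tuesday's with a gain of 29 percentage points, 15.6% after Wednesday's and 15.6% after Saturday's.

    partner + triple product → tetra adduct + by-product (k = 0.0190 /M/s, Ea = 65.0 kJ/mol)
    partner + bis adduct → triple product + by-product (k = 1.10 /M/s, Ea = 41.0 kJ/mol)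
    starting material + partner → mono adduct + by-product (k = 0.490 /M/s, Ea = 58.0 kJ/mol)
    partner + mono adduct → bis adduct + by-product (k = 0.920 /M/s, Ea = 62.0 kJ/mol)
    bis adduct → side product (k = 0.0260 /s, Ea = 78.0 kJ/mol)
    (constants at 50 °C)

The equations price each species: mono adduct 1 partner, bis adduct and side product 2, triple product 3, tetra adduct 4. At 15.0 min the flask holds 0% of its partner, and its species, with that partner counted, add up to 1.10 against the budget of 1.10. The neighbour flask charged with 0.12 M of starting material has a budget of 2.75, larger than the larch run's. At 15.0 min that neighbour holds 0.0734% of its partner, its species, with that partner counted, add up to 2.75, and of its starting material 1.43% is left, 24.9% is side product, 7.20% is tetra adduct and 64.8% is triple product.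

All runs were generated by integration with constants of no real substance, and the scatter is random.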